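**Retrosynthetic overview**

- Last bond is the ester C–O: a lipase acylates only the primary OH of the indolyl 1,3-diol with linoleic acid.
- Before that, the C6–prenyl bond is made by α-selective Suzuki–Miyaura coupling on a 6-bromoindole; the silyl ethers then come off with fluoride, never acid.
- The pyrrole ring of the indole is the only ring formed in the route (benzene ring from 5-bromo-2-iodoaniline), by palladium-catalysed annulation with a β-branched aldehyde.
- The aldehyde comes from a 4-substituted γ-butyrolactone (ring already present in furan-2(5H)-one, opened as a Weinreb amide); the tertiary carbinol comes from Mukaiyama hydration of an isopropenyl group.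
- The stereocentre is set first, by rhodium/(R)-BINAP-catalysed asymmetric 1,4-addition of an isopropenylboronate to furan-2(5H)-one, and is never α to a carbonyl afterwards.

Assumption: the facial sense of the rhodium/(R)-BINAP addition is taken from the established model for cyclic enones and unsaturated lactones ((S)-BINAP gives (S)-3-substituted cyclohexanones), which maps to the (R)-4-isopropenyl lactone; sign and ee are checked by chiral GC before going on.

**Route**

Step 1
Reactants: 1 furan-2(5H)-one; 2 4,4,5,5-tetramethyl-2-(prop-1-en-2-yl)-1,3,2-dioxaborolane (isopropenylboronic acid pinacol ester)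
Product: 3 (4R)-4-(prop-1-en-2-yl)oxolan-2-one
Conditions: [Rh(OH)(cod)]2 (2.5 mol %), (R)-BINAP (5.5 mol %), 2 (2.5 equiv, two portions), 1,4-dioxane/H2O (10:1), 50 °C
Reagents that add atoms: none
Why: Hayashi–Miyaura asymmetric 1,4-addition, in which the (R)-BINAP–rhodium alkenyl species adds to one face of the butenolide and water protonates the rhodium enolate, setting the only stereocentre as (R).

Step 2
Reactants: 3 (4R)-4-(prop-1-en-2-yl)oxolan-2-one
Product: 4 (4S)-4-(2-hydroxypropan-2-yl)oxolan-2-one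
Conditions: Co(acac)2 (20 mol %), PhSiH3 (2.2 equiv), O2 (1 atm), THF, rt
Reagents that add atoms: dioxygen, O=O
Why: Mukaiyama hydration (cobalt hydride hydrogen-atom transfer, O2 capture, reduction of the cobalt peroxide by silane) gives the Markovnikov tertiary alcohol under neutral conditions without touching the adjacent C–H stereocentre; the descriptor changes to S only because the priorities change.

Step 3
Reactants: 4 (4S)-4-(2-hydroxypropan-2-yl)oxolan-2-one
Product: 5 (4S)-4-{2-[(triethylsilyl)oxy]propan-2-yl}oxolan-2-one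
Conditions: TESOTf (1.3 equiv), 2,6-lutidine (2 equiv), CH2Cl2, −78 to 0 °C
Reagents that add atoms: triethylsilyl trifluoromethanesulfonate, CC[Si](CC)(CC)OS(=O)(=O)C(F)(F)F
Why: silyl triflate silylation of the hindered tertiary alcohol, done at once so that the hydroxy lactone cannot translactonise and so that no lactol can form later.

Step 4
Reactants: 5 (4S)-4-{2-[(triethylsilyl)oxy]propan-2-yl}oxolan-2-one
Product: 6 (3S)-3-(hydroxymethyl)-N-methoxy-N,4-dimethyl-4-[(triethylsilyl)oxy]pentanamide
Conditions: MeNH(OMe)·HCl (3 equiv), AlMe3 (3 equiv), CH2Cl2, 0 °C to rt; crude product used directly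
Reagents that add atoms: N,O-dimethylhydroxylamine hydrochloride, CNOC.Cl
Why: Weinreb aminolysis of the lactone by the aluminium amide formed in the flask opens the ring to the hydroxy amide without affecting the β-stereocentre.

Step 5
Reactants: 6 (3S)-3-(hydroxymethyl)-N-methoxy-N,4-dimethyl-4-[(triethylsilyl)oxy]pentanamide
Product: 7 (3S)-3-({[tert-butyl(dimethyl)silyl]oxy}methyl)-N-methoxy-N,4-dimethyl-4-[(triethylsilyl)oxy]pentanamide
Conditions: TBSCl (1.5 equiv), imidazole (3 equiv), DMF, 0 °C to rt
Reagents that add atoms: tert-butyldimethylsilyl chloride, CC(C)(C)[Si](C)(C)Cl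
Why: standard silylation of the only free (primary) hydroxyl, which blocks relactonisation of the γ-hydroxy amide.

Step 6
Reactants: 7 (3S)-3-({[tert-butyl(dimethyl)silyl]oxy}methyl)-N-methoxy-N,4-dimethyl-4-[(triethylsilyl)oxy]pentanamide
Product: 8 (3S)-3-({[tert-butyl(dimethyl)silyl]oxy}methyl)-4-methyl-4-[(triethylsilyl)oxy]pentanal
Conditions: i-Bu2AlH (1.3 equiv), THF, −78 °C; then aqueous potassium sodium tartrate
Reagents that add atoms: none
Why: Weinreb amide reduction stops at the chelated tetrahedral aluminium adduct, which releases the aldehyde only on work-up, and the stereocentre is β to the new carbonyl so it cannot epimerise.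

Step 7
Reactants: 8 (3S)-3-({[tert-butyl(dimethyl)silyl]oxy}methyl)-4-methyl-4-[(triethylsilyl)oxy]pentanal; 9 5-bromo-2-iodoaniline
Product: 11 6-bromo-3-[(2S)-1-{[tert-butyl(dimethyl)silyl]oxy}-3-methyl-3-[(triethylsilyl)oxy]butan-2-yl]-1H-indole, via N-aryl imine 10 (not isolated)
Conditions: 9 (1.2 equiv), Pd(OAc)2 (10 mol %), DABCO (3 equiv), degassed DMF, 85 °C
Reagents that add atoms: none
Why: palladium-catalysed aniline–aldehyde indole annulation (imine/enamine formation, oxidative addition of the C–I bond, intramolecular Heck-type cyclisation) is regiospecific for the 6-bromoindole, leaves the slower C–Br bond alone, and is non-acidic so the β-stereocentre and tertiary silyl ether survive.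

Step 8
Reactants: 11 6-bromo-3-[(2S)-1-{[tert-butyl(dimethyl)silyl]oxy}-3-methyl-3-[(triethylsilyl)oxy]butan-2-yl]-1H-indole; 12 4,4,5,5-tetramethyl-2-(3-methylbut-2-en-1-yl)-1,3,2-dioxaborolane (prenylboronic acid pinacol ester)
Product: 13 3-[(2S)-1-{[tert-butyl(dimethyl)silyl]oxy}-3-methyl-3-[(triethylsilyl)oxy]butan-2-yl]-6-(3-methylbut-2-en-1-yl)-1H-indole
Conditions: 12 (1.5 equiv), PdCl2(IPent)(3-chloropyridine) (3 mol %), KOH (5 M aq, 3 equiv), THF, 65 °C
Reagents that add atoms: none
Why: Suzuki–Miyaura coupling of an allylboronate in which the very bulky carbene ligand forces reductive elimination at the unsubstituted terminus, giving the linear prenyl arene and not the reverse-prenyl isomer.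

Step 9
Reactants: 13 3-[(2S)-1-{[tert-butyl(dimethyl)silyl]oxy}-3-methyl-3-[(triethylsilyl)oxy]butan-2-yl]-6-(3-methylbut-2-en-1-yl)-1H-indole
Product: 14 (2S)-3-methyl-2-[6-(3-methylbut-2-en-1-yl)-1H-indol-3-yl]butane-1,3-diol
Conditions: Bu4NF (4 equiv), THF, 0 to 40 °C
Reagents that add atoms: none
Why: fluoride-driven desilylation removes both silyl ethers under basic conditions, avoiding acid that could ionise the tertiary carbinol next to the indolyl-bearing stereocentre or attack the prenyl group.

Step 10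
Reactants: 14 (2S)-3-methyl-2-[6-(3-methylbut-2-en-1-yl)-1H-indol-3-yl]butane-1,3-diol; 15 (9Z,12Z)-octadeca-9,12-dienoic acid (linoleic acid)
Product: 16 (2S)-3-hydroxy-3-methyl-2-[6-(3-methylbut-2-en-1-yl)-1H-indol-3-yl]butyl (9Z,12Z)-octadeca-9,12-dienoate
Conditions: immobilised Candida antarctica lipase B (a lipase, serine hydrolase class, EC 3.1.1.3), 15 (1.3 equiv), 4 Å molecular sieves, toluene, 45 °C, N2, dark
Reagents that add atoms: none
Why: lipase-catalysed esterification through an acyl-enzyme transfers the linoleoyl group only to the primary hydroxyl (tertiary OH and indole N–H are not accepted) under neutral conditions that preserve the skipped Z,Z-diene, the prenyl group and the stereocentre, with the sieves removing water to drive the equilibrium.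

**Compound list**

1 | furan-2(5H)-one | O=C1C=CCO1 | starting material
2 | 4,4,5,5-tetramethyl-2-(prop-1-en-2-yl)-1,3,2-dioxaborolane | CC(=C)B1OC(C)(C)C(C)(C)O1 | starting material
3 | (4R)-4-(prop-1-en-2-yl)oxolan-2-one | O=C1C[C@H](C(C)=C)CO1 | intermediate
4 | (4S)-4-(2-hydroxypropan-2-yl)oxolan-2-one | O=C1C[C@H](C(C)(C)O)CO1 | intermediate
5 | (4S)-4-{2-[(triethylsilyl)oxy]propan-2-yl}oxolan-2-one | O=C1C[C@H](C(C)(C)O[Si](CC)(CC)CC)CO1 | intermediate
6 | (3S)-3-(hydroxymethyl)-N-methoxy-N,4-dimethyl-4-[(triethylsilyl)oxy]pentanamide | CON(C)C(=O)C[C@@H](CO)C(C)(C)O[Si](CC)(CC)CC | intermediate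
7 | (3S)-3-({[tert-butyl(dimethyl)silyl]oxy}methyl)-N-methoxy-N,4-dimethyl-4-[(triethylsilyl)oxy]pentanamide | CON(C)C(=O)C[C@@H](CO[Si](C)(C)C(C)(C)C)C(C)(C)O[Si](CC)(CC)CC | intermediate
8 | (3S)-3-({[tert-butyl(dimethyl)silyl]oxy}methyl)-4-methyl-4-[(triethylsilyl)oxy]pentanal | O=CC[C@@H](CO[Si](C)(C)C(C)(C)C)C(C)(C)O[Si](CC)(CC)CC | intermediate
9 | 5-bromo-2-iodoaniline | Nc1cc(Br)ccc1I | starting material
10 | (1E,3S)-N-(5-bromo-2-iodophenyl)-3-({[tert-butyl(dimethyl)silyl]oxy}methyl)-4-methyl-4-[(triethylsilyl)oxy]pentan-1-imine | Brc1ccc(I)c(c1)/N=C/C[C@@H](CO[Si](C)(C)C(C)(C)C)C(C)(C)O[Si](CC)(CC)CC | intermediate (not isolated)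
11 | 6-bromo-3-[(2S)-1-{[tert-butyl(dimethyl)silyl]oxy}-3-methyl-3-[(triethylsilyl)oxy]butan-2-yl]-1H-indole | CC(C)(C)[Si](C)(C)OC[C@H](c1c[nH]c2cc(Br)ccc12)C(C)(C)O[Si](CC)(CC)CC | intermediate
12 | 4,4,5,5-tetramethyl-2-(3-methylbut-2-en-1-yl)-1,3,2-dioxaborolane | CC(C)=CCB1OC(C)(C)C(C)(C)O1 | starting material
13 | 3-[(2S)-1-{[tert-butyl(dimethyl)silyl]oxy}-3-methyl-3-[(triethylsilyl)oxy]butan-2-yl]-6-(3-methylbut-2-en-1-yl)-1H-indole | CC(C)(C)[Si](C)(C)OC[C@H](c1c[nH]c2cc(CC=C(C)C)ccc12)C(C)(C)O[Si](CC)(CC)CC | intermediate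
14 | (2S)-3-methyl-2-[6-(3-methylbut-2-en-1-yl)-1H-indol-3-yl]butane-1,3-diol | OC[C@H](c1c[nH]c2cc(CC=C(C)C)ccc12)C(C)(C)O | intermediate
15 | (9Z,12Z)-octadeca-9,12-dienoic acid | CCCCC/C=C\C/C=C\CCCCCCCC(=O)O | starting material
16 | (2S)-3-hydroxy-3-methyl-2-[6-(3-methylbut-2-en-1-yl)-1H-indol-3-yl]butyl (9Z,12Z)-octadeca-9,12-dienoate | CCCCC/C=C\C/C=C\CCCCCCCC(=O)OC[C@H](c1c[nH]c2cc(CC=C(C)C)ccc12)C(C)(C)O | target

**Step count and risks**

Total step count: 10. Longest linear sequence: 10 steps (1 to 16).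

The three steps most likely to fail:

Step 1. Furan-2(5H)-one is a sluggish acceptor and the 1,1-disubstituted alkenylboronate can protodeboronate faster than it adds, so yield or ee may fall short. The fallback sets out again from 1 and transfers the small vinyl group instead (potassium vinyltrifluoroborate, [Rh(OH)(cod)]2/(R)-BINAP, dioxane/H2O, 60 °C), giving (4R)-4-ethenyloxolan-2-one F1. Wacker–Tsuji oxidation (PdCl2, CuCl, O2, DMF/H2O, rt) turns the vinyl group into the methyl ketone (4S)-4-acetyloxolan-2-one F2, which is used promptly. Chemoselective addition of MeMgBr with CeCl3 (THF, −78 °C) to the ketone in the presence of the lactone then gives 4, where the route is rejoined; the tertiary carbinol is thus built by carbonyl addition and not by alkene hydration.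

Step 7. The aldehyde carries a very bulky β-carbon, which may slow enamine formation and cyclisation, and the C–Br bond must stay intact. The fallback sets out from 5 and builds the indole by nitroarene substitution and reductive cyclisation. The lithium enolate of 5 (LiN(SiMe3)2, 2.2 equiv, THF, −78 °C) displaces fluoride from 4-bromo-1-fluoro-2-nitrobenzene to give (3R,4S)-3-(4-bromo-2-nitrophenyl)-4-{2-[(triethylsilyl)oxy]propan-2-yl}oxolan-2-one F3; this is the 3,4-trans isomer, and its C-3 centre later becomes indole C-3, so its configuration does not matter. Reduction with i-Bu2AlH (CH2Cl2, −78 °C) gives the lactol (3R,4S)-3-(4-bromo-2-nitrophenyl)-4-{2-[(triethylsilyl)oxy]propan-2-yl}oxolan-2-ol F4 as an anomer mixture. Fe powder with NH4Cl (EtOH/H2O, 70 °C) reduces the nitro group without touching C–Br, and the amino lactol (3R,4S)-3-(2-amino-4-bromophenyl)-4-{2-[(triethylsilyl)oxy]propan-2-yl}oxolan-2-ol F5 cyclises and dehydrates in the same pot to (2S)-2-(6-bromo-1H-indol-3-yl)-3-methyl-3-[(triethylsilyl)oxy]butan-1-ol F6. Silylation of the primary alcohol (TBSCl, imidazole, DMF) returns to the route at 11.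

Step 8. Allylboronates can couple at either terminus, so some reverse-prenyl isomer, or alkene isomerisation under the strong base, is possible. The fallback sets out from 11 and first couples the unsubstituted allyl group, for which the α/γ question does not arise (allylboronic acid pinacol ester, same palladium catalyst, KOH, THF, 65 °C), giving 3-[(2S)-1-{[tert-butyl(dimethyl)silyl]oxy}-3-methyl-3-[(triethylsilyl)oxy]butan-2-yl]-6-(prop-2-en-1-yl)-1H-indole F7. Olefin cross-metathesis with excess 2-methylbut-2-ene (second-generation Grubbs catalyst, RuCl2(=CHPh)(PCy3)(H2IMes), CH2Cl2, 40 °C) then converts allyl into prenyl and returns to the route at 13.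

Further compounds
F1 | step 1 | (4R)-4-ethenyloxolan-2-one | O=C1C[C@H](C=C)CO1
F2 | step 1 | (4S)-4-acetyloxolan-2-one | O=C1C[C@H](C(C)=O)CO1
F3 | step 7 | (3R,4S)-3-(4-bromo-2-nitrophenyl)-4-{2-[(triethylsilyl)oxy]propan-2-yl}oxolan-2-one | O=C1[C@@H](c2ccc(Br)cc2[N+](=O)[O-])[C@H](C(C)(C)O[Si](CC)(CC)CC)CO1
F4 | step 7 | (3R,4S)-3-(4-bromo-2-nitrophenyl)-4-{2-[(triethylsilyl)oxy]propan-2-yl}oxolan-2-ol (anomer mixture) | OC1[C@@H](c2ccc(Br)cc2[N+](=O)[O-])[C@H](C(C)(C)O[Si](CC)(CC)CC)CO1
F5 | step 7 | (3R,4S)-3-(2-amino-4-bromophenyl)-4-{2-[(triethylsilyl)oxy]propan-2-yl}oxolan-2-ol (anomer mixture, not isolated) | OC1[C@@H](c2ccc(Br)cc2N)[C@H](C(C)(C)O[Si](CC)(CC)CC)CO1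
F6 | step 7 | (2S)-2-(6-bromo-1H-indol-3-yl)-3-methyl-3-[(triethylsilyl)oxy]butan-1-ol | OC[C@H](c1c[nH]c2cc(Br)ccc12)C(C)(C)O[Si](CC)(CC)CC
F7 | step 8 | 3-[(2S)-1-{[tert-butyl(dimethyl)silyl]oxy}-3-methyl-3-[(triethylsilyl)oxy]butan-2-yl]-6-(prop-2-en-1-yl)-1H-indole | CC(C)(C)[Si](C)(C)OC[C@H](c1c[nH]c2cc(CC=C)ccc12)C(C)(C)O[Si](CC)(CC)CC
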